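**Plan**

Ring numbering: cyclopentane C1 (quaternary: CH3 and CH2CH2CO2H), C2 (CH–CH2OAr), C3 (CH–CH3), C4 (CH2), C5 (CH–CH=CMe2).
Cuts: (i) the aryl C7–O bond of the chromenone ether; (ii) in one operation, ring bond C1–C5 and the CH2–CH2 bond of the propanoic arm; (iii) C4–C5 (sp3–sp2); (iv) C1–C2; (v) C2–C3.
Forward: C2–C3 (ketene–aldehyde [2+2]), C1–C2 (lactone opening) and C4–C5 (Negishi coupling) build an acyclic 1,6-diene. The only carbocycle is then closed, and the preformed chromenone is attached afterwards.
Enabling feature: C5 is allylic to the exocyclic CH=CMe2 bond and bonded to C1, which carries a CH2–CH2CO2H arm. C1–C5 is therefore the bond of a 5-exo closure of a tertiary radical made by adding •CH2CO2R to an isopropenyl group. The CH=CMe2 bond is what remains after β-scission of a leaving group on the CMe2 carbon.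
Stereochemistry: C3 and C2 come from a catalyst-controlled cis-β-lactone and its invertive SN2 opening. C1 and C5 come from the chair-like 5-exo transition state, in which the target's relative configuration has every larger group equatorial.

Key step: step 9

Assumption: O-trimethylsilylquinine is taken to deliver the (3R,4R)-lactone 4; if the sense of induction is the opposite, the pseudo-enantiomeric O-trimethylsilylquinidine takes its place and nothing else changes.

**Route**

Step 1
Reactants: 1 propanoyl chloride; 2 2-[(tert-butyldimethylsilyl)oxy]acetaldehyde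
Product: 4 (3R,4R)-4-{[(tert-butyldimethylsilyl)oxy]methyl}-3-methyloxetan-2-one, via methylketene 3 (not isolated)
Conditions: O-trimethylsilylquinine (10 mol %), LiClO4, iPr2NEt, CH2Cl2/Et2O, −78 °C
Reagents that add atoms: none
Why: Cinchona-alkaloid/lithium-salt co-catalysed ketene–aldehyde [2+2] cyclocondensation: 3, made in situ by dehydrochlorination of 1, is bound by the chiral amine as its Z-enolate and adds to the lithium-activated aldehyde through a closed transition state, which makes the two new stereocentres cis and fixes their absolute configuration (lactone C3 is the future ring C3, lactone C4 the future ring C2).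

Step 2
Reactants: 4 (3R,4R)-4-{[(tert-butyldimethylsilyl)oxy]methyl}-3-methyloxetan-2-one; 5 isopropenylmagnesium bromide
Product: 6 (2R,3R)-3-{[(tert-butyldimethylsilyl)oxy]methyl}-2,4-dimethylpent-4-enoic acid
Conditions: CuBr·SMe2 (15 mol %), THF/Me2S, −30 to 0 °C; then cold 1 M HCl
Reagents that add atoms: none
Why: Copper-catalysed SN2 alkyl–oxygen opening of a β-lactone by a Grignard reagent: the soft alkenylcopper nucleophile attacks lactone C4 anti to the carboxylate leaving group, so that this centre is inverted to the configuration of ring C2 while the α-methyl centre is untouched.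

Step 3
Reactants: 6 (2R,3R)-3-{[(tert-butyldimethylsilyl)oxy]methyl}-2,4-dimethylpent-4-enoic acid
Product: 7 (2R,3R)-3-{[(tert-butyldimethylsilyl)oxy]methyl}-2,4-dimethylpent-4-en-1-ol
Conditions: LiAlH4, Et2O, 0 °C to rt; then H2O
Reagents that add atoms: none
Why: Lithium aluminium hydride reduction of a carboxylic acid to the primary alcohol, which leaves the silyl ether, the 1,1-disubstituted alkene and both stereocentres untouched.

Step 4
Reactants: 7 (2R,3R)-3-{[(tert-butyldimethylsilyl)oxy]methyl}-2,4-dimethylpent-4-en-1-ol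
Product: 8 tert-butyl{[(2R,3R)-4-iodo-3-methyl-2-(prop-1-en-2-yl)butyl]oxy}dimethylsilane
Conditions: I2, PPh3, imidazole, CH2Cl2, 0 °C
Reagents that add atoms: iodine, II
Why: Appel-type iodination of an unhindered primary alcohol under buffered, near-neutral conditions that spare the silyl ether and the alkene.

Step 5
Reactants: 9 2-methylbut-3-yn-2-ol
Product: 11 (E)-4-iodo-2-methylbut-3-en-2-ol, via the O,C-bis(chlorozirconocene) (E)-alkenyl alkoxide 10 (not isolated)
Conditions: Cp2Zr(H)Cl (2.1 equiv), THF, rt, dark; then I2, 0 °C; aqueous work-up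
Reagents that add atoms: iodine, II; zirconocene chloride hydride, [H][Zr](Cl)(C1C=CC=C1)C1C=CC=C1 (zirconium of 10 only)
Why: Syn-hydrozirconation of the terminal alkyne places zirconium on the terminal carbon (the first equivalent is consumed by the hydroxyl group), and iodinolysis with retention gives the E-iodoalkene.

Step 6
Reactants: 8 tert-butyl{[(2R,3R)-4-iodo-3-methyl-2-(prop-1-en-2-yl)butyl]oxy}dimethylsilane; 11 (E)-4-iodo-2-methylbut-3-en-2-ol
Product: 13 (3E,6S,7R)-7-{[(tert-butyldimethylsilyl)oxy]methyl}-2,6,8-trimethylnona-3,8-dien-2-ol, via {(2R,3R)-4-[(tert-butyldimethylsilyl)oxy]-2-methyl-3-(prop-1-en-2-yl)butyl}zinc iodide 12 (not isolated)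
Conditions: Zn dust, LiCl, THF, 40 °C; then 11, Pd(OAc)2 (2 mol %), SPhos (4 mol %), THF, rt
Reagents that add atoms: zinc, [Zn] (zinc of 12 only)
Why: Negishi sp3–sp2 cross-coupling: direct zinc insertion into the primary iodide and palladium-catalysed coupling with retention of the E geometry forge the future C4–C5 bond, the weakly basic alkylzinc iodide tolerating the tertiary hydroxyl group on the time scale of the coupling.

Step 7
Reactants: 13 (3E,6S,7R)-7-{[(tert-butyldimethylsilyl)oxy]methyl}-2,6,8-trimethylnona-3,8-dien-2-ol; 14 2,6-difluoropyridine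
Product: 16 2-{[(3E,6S,7R)-7-{[(tert-butyldimethylsilyl)oxy]methyl}-2,6,8-trimethylnona-3,8-dien-2-yl]oxy}-6-fluoropyridine, via the sodium alkoxide of 13 15 (not isolated)
Conditions: NaH, THF/DMF, 0 to 50 °C, excess 14
Reagents that add atoms: sodium hydride, [Na+].[H-] (sodium of 15 only)
Why: Nucleophilic aromatic substitution of one fluoride of the doubly activated pyridine by the tertiary alkoxide installs a radical leaving group on the CMe2 carbon without touching the silyl ether.

Step 8
Reactants: 17 tert-butyl bromoacetate; 18 potassium O-ethyl dithiocarbonate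
Product: 19 tert-butyl 2-[(ethoxycarbonothioyl)sulfanyl]acetate
Conditions: acetone, 0 °C to rt
Reagents that add atoms: none
Why: SN2 displacement of an α-bromo ester by the soft xanthate sulfur.

Step 9
Reactants: 16 2-{[(3E,6S,7R)-7-{[(tert-butyldimethylsilyl)oxy]methyl}-2,6,8-trimethylnona-3,8-dien-2-yl]oxy}-6-fluoropyridine; 19 tert-butyl 2-[(ethoxycarbonothioyl)sulfanyl]acetate
Product: 20 tert-butyl 3-[(1R,2R,3S,5S)-2-{[(tert-butyldimethylsilyl)oxy]methyl}-1,3-dimethyl-5-(2-methylprop-1-en-1-yl)cyclopentyl]propanoate
Conditions: 19 (2 equiv), dilauroyl peroxide (in portions, stoichiometric in total), degassed EtOAc, reflux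
Reagents that add atoms: none
Why: Proposed new method: undecyl radicals from the peroxide release •CH2CO2tBu from 19, this electrophilic radical adds to the CH2 terminus of the isopropenyl group of 16, the resulting tertiary C1 radical attacks the alkene carbon that becomes C5, and the secondary radical so formed expels the 6-fluoropyridin-2-yloxyl radical by β-scission of the tertiary C–O bond, which places the CH=CMe2 double bond in one position only. The closest known reaction types are xanthate-transfer addition–cyclisation cascades on 1,6-dienes and radical allylation with allylic 6-fluoropyridyl ethers, and what is new is their merger into one ring closure that ends at a quaternary carbon. The cyclopentane closes in the 5-exo-trig mode, 6-endo attack being blocked because that alkene carbon is flanked by the fully substituted CMe2O carbon. C5 is set by the chair-like transition state with the C2 CH2OTBS and C3 methyl groups both pseudo-equatorial (C2 substituent trans, C3 substituent cis to the new alkenyl group), and C1 by the larger CH2CH2CO2tBu arm of the planar radical taking the pseudo-equatorial site, which places it cis to the alkenyl group and the methyl group trans. The electrophilic radical must choose the isopropenyl group over the internal alkene, which the terminal, 1,1-dialkyl-substituted and more nucleophilic character of the former secures, and the tertiary radical must live long enough to cyclise, which the reversible, degenerate xanthate transfer secures. Since the expelled aryloxyl radical does not carry a chain, the peroxide is used in stoichiometric amount.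

Step 10
Reactants: 20 tert-butyl 3-[(1R,2R,3S,5S)-2-{[(tert-butyldimethylsilyl)oxy]methyl}-1,3-dimethyl-5-(2-methylprop-1-en-1-yl)cyclopentyl]propanoate
Product: 21 tert-butyl 3-[(1R,2R,3S,5S)-2-(hydroxymethyl)-1,3-dimethyl-5-(2-methylprop-1-en-1-yl)cyclopentyl]propanoate
Conditions: HF·pyridine, THF, 0 °C to rt
Reagents that add atoms: none
Why: Fluoride-induced cleavage of the primary silyl ether under buffered conditions that spare the tert-butyl ester and the trisubstituted alkene.

Step 11
Reactants: 21 tert-butyl 3-[(1R,2R,3S,5S)-2-(hydroxymethyl)-1,3-dimethyl-5-(2-methylprop-1-en-1-yl)cyclopentyl]propanoate; 22 7-bromo-2H-chromen-2-one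
Product: 23 tert-butyl 3-[(1R,2R,3S,5S)-1,3-dimethyl-5-(2-methylprop-1-en-1-yl)-2-{[(2-oxo-2H-chromen-7-yl)oxy]methyl}cyclopentyl]propanoate
Conditions: tBuBrettPhos Pd G3 (3 mol %), Cs2CO3, toluene, 90 °C
Reagents that add atoms: none
Why: Palladium-catalysed C–O cross-coupling (Buchwald–Hartwig etherification) of a primary alcohol with an aryl bromide: the bulky biaryl phosphine speeds reductive elimination over β-hydride elimination, the carbonate base spares lactone and ester, and the oxygen stays on the terpenoid carbon so that no stereocentre is involved.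

Step 12
Reactants: 23 tert-butyl 3-[(1R,2R,3S,5S)-1,3-dimethyl-5-(2-methylprop-1-en-1-yl)-2-{[(2-oxo-2H-chromen-7-yl)oxy]methyl}cyclopentyl]propanoate
Product: 25 ferulsinaic acid, 3-[(1R,2R,3S,5S)-1,3-dimethyl-5-(2-methylprop-1-en-1-yl)-2-{[(2-oxo-2H-chromen-7-yl)oxy]methyl}cyclopentyl]propanoic acid, via its trimethylsilyl ester 24 (not isolated)
Conditions: TMSOTf, 2,6-lutidine, CH2Cl2, 0 °C; then aqueous pH 4 buffer
Reagents that add atoms: trimethylsilyl triflate, C[Si](C)(C)OS(=O)(=O)C(F)(F)F (silyl group of 24 only)
Why: Silyl-triflate-mediated cleavage of the tert-butyl ester (loss of isobutene, lutidine as proton trap) followed by hydrolysis of the silyl ester frees the acid without aqueous base, which would open the chromenone lactone, and without free strong acid, which would protonate the trisubstituted alkene.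

**Compound list**

1 | propanoyl chloride | CCC(=O)Cl | starting material
2 | 2-[(tert-butyldimethylsilyl)oxy]acetaldehyde | CC(C)(C)[Si](C)(C)OCC=O | starting material
3 | methylketene | CC=C=O | intermediate
4 | (3R,4R)-4-{[(tert-butyldimethylsilyl)oxy]methyl}-3-methyloxetan-2-one (cis) | O=C1[C@H](C)[C@H](CO[Si](C)(C)C(C)(C)C)O1 | intermediate
5 | isopropenylmagnesium bromide | CC(=C)[Mg]Br | starting material
6 | (2R,3R)-3-{[(tert-butyldimethylsilyl)oxy]methyl}-2,4-dimethylpent-4-enoic acid | OC(=O)[C@H](C)[C@@H](CO[Si](C)(C)C(C)(C)C)C(C)=C | intermediate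
7 | (2R,3R)-3-{[(tert-butyldimethylsilyl)oxy]methyl}-2,4-dimethylpent-4-en-1-ol | OC[C@H](C)[C@@H](CO[Si](C)(C)C(C)(C)C)C(C)=C | intermediate
8 | tert-butyl{[(2R,3R)-4-iodo-3-methyl-2-(prop-1-en-2-yl)butyl]oxy}dimethylsilane | IC[C@H](C)[C@@H](CO[Si](C)(C)C(C)(C)C)C(C)=C | intermediate
9 | 2-methylbut-3-yn-2-ol | CC(C)(O)C#C | starting material
10 | O,C-bis(chlorozirconocene) (E)-alkenyl alkoxide of 9 | CC(C)(O[Zr](Cl)(C1C=CC=C1)C1C=CC=C1)/C=C/[Zr](Cl)(C1C=CC=C1)C1C=CC=C1 | intermediate
11 | (E)-4-iodo-2-methylbut-3-en-2-ol | CC(C)(O)/C=C/I | intermediate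
12 | {(2R,3R)-4-[(tert-butyldimethylsilyl)oxy]-2-methyl-3-(prop-1-en-2-yl)butyl}zinc iodide | I[Zn]C[C@H](C)[C@@H](CO[Si](C)(C)C(C)(C)C)C(C)=C | intermediate
13 | (3E,6S,7R)-7-{[(tert-butyldimethylsilyl)oxy]methyl}-2,6,8-trimethylnona-3,8-dien-2-ol | CC(C)(O)/C=C/C[C@H](C)[C@@H](CO[Si](C)(C)C(C)(C)C)C(C)=C | intermediate
14 | 2,6-difluoropyridine | Fc1cccc(F)n1 | starting material
15 | sodium alkoxide of 13 | CC(C)([O-])/C=C/C[C@H](C)[C@@H](CO[Si](C)(C)C(C)(C)C)C(C)=C.[Na+] | intermediate
16 | 2-{[(3E,6S,7R)-7-{[(tert-butyldimethylsilyl)oxy]methyl}-2,6,8-trimethylnona-3,8-dien-2-yl]oxy}-6-fluoropyridine | CC(C)(Oc1cccc(F)n1)/C=C/C[C@H](C)[C@@H](CO[Si](C)(C)C(C)(C)C)C(C)=C | intermediate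
17 | tert-butyl bromoacetate | CC(C)(C)OC(=O)CBr | starting material
18 | potassium O-ethyl dithiocarbonate | CCOC(=S)[S-].[K+] | starting material
19 | tert-butyl 2-[(ethoxycarbonothioyl)sulfanyl]acetate | CCOC(=S)SCC(=O)OC(C)(C)C | intermediate
20 | tert-butyl 3-[(1R,2R,3S,5S)-2-{[(tert-butyldimethylsilyl)oxy]methyl}-1,3-dimethyl-5-(2-methylprop-1-en-1-yl)cyclopentyl]propanoate | CC(C)=C[C@@H]1C[C@H](C)[C@@H](CO[Si](C)(C)C(C)(C)C)[C@]1(C)CCC(=O)OC(C)(C)C | intermediate
21 | tert-butyl 3-[(1R,2R,3S,5S)-2-(hydroxymethyl)-1,3-dimethyl-5-(2-methylprop-1-en-1-yl)cyclopentyl]propanoate | CC(C)=C[C@@H]1C[C@H](C)[C@@H](CO)[C@]1(C)CCC(=O)OC(C)(C)C | intermediate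
22 | 7-bromo-2H-chromen-2-one | O=c1ccc2ccc(Br)cc2o1 | starting material
23 | tert-butyl ester of ferulsinaic acid | CC(C)=C[C@@H]1C[C@H](C)[C@@H](COc2ccc3ccc(=O)oc3c2)[C@]1(C)CCC(=O)OC(C)(C)C | intermediate
24 | trimethylsilyl ester of ferulsinaic acid | CC(C)=C[C@@H]1C[C@H](C)[C@@H](COc2ccc3ccc(=O)oc3c2)[C@]1(C)CCC(=O)O[Si](C)(C)C | intermediate
25 | ferulsinaic acid | CC(C)=C[C@@H]1C[C@H](C)[C@@H](COc2ccc3ccc(=O)oc3c2)[C@]1(C)CCC(=O)O | target

**Counts and risks**

Total step count: 12. Longest linear sequence: 10 steps (1, 2, 3, 4, 6, 7, 9, 10, 11, 12).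

Steps most likely to fail:

1. Step 9 (Proposed new method). The planar C1 radical may not discriminate well enough between its methyl group and its ester arm. It may also be intercepted by xanthate transfer and elimination before the ring closes, and the starting radical may attack the internal alkene directly. The fallback uses known chemistry, sets out from 16 and comes back at 20. Chemoselective epoxidation of the isopropenyl group with mCPBA gives the 2-methyloxirane F1. Titanocene(III) chloride (Cp2TiCl2, Mn, THF) opens it reductively to the tertiary β-titanoxy radical (titanocene(III)-mediated epoxide opening/5-exo radical cyclisation). Its very large CH2OTi arm takes the equatorial site of the same chair, and the cyclised radical loses the same leaving group, giving the neopentyl alcohol F2. Dess–Martin oxidation gives the aldehyde F3. A Wittig reaction with tert-butyl (triphenylphosphoranylidene)acetate gives the E-enoate F4. Copper-hydride conjugate reduction with [(Ph3P)CuH]6 then gives 20.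

2. Step 2. The Grignard/copper reagent may attack the acyl carbon, or act as a base and trigger β-elimination to the unsaturated acid, instead of substituting at the hindered lactone C4. The fallback replaces the lactone chemistry by a sigmatropic construction of the same C2–C3 bond. It sets out from 1, with commercial 3-methylbut-2-en-1-ol as the new partner, and comes back at 6. The alcohol is silylated to the prenyl silyl ether F5. SeO2/tBuOOH oxidises the E-methyl group of F5 to the allylic alcohol F6, and acylation with 1 gives the propanoate F7. An enantioselective Ireland–Claisen rearrangement then gives (2R,3R)-6. It runs through the Z(O)-boron enolate formed with a C2-symmetric bromodiazaborolidine derived from 1,2-diphenylethane-1,2-diamine bis-sulfonamide and iPr2NEt in CH2Cl2. With the E-alkene and the Z(O)-enolate both equatorial in the chair, the 2,3-syn acid results.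

3. Step 11. With this β-branched, hindered alcohol, reductive elimination from the palladium alkoxide may lose to β-hydride elimination, and the alkoxide may open the lactone of 22. In the fallback the chromenone is built on the ether instead of being coupled as a whole. It sets out from 21 and comes back at 23. A Mitsunobu reaction with 2,4-dihydroxybenzaldehyde (DIAD, PPh3) occurs at the free 4-hydroxyl group, because the 2-hydroxyl group is tied up in a hydrogen bond to the aldehyde. This gives the 4-alkoxy-2-hydroxybenzaldehyde F8. Heating F8 with (triphenylphosphoranylidene)ketene in toluene acylates the phenol and closes the pyranone ring by an intramolecular Wittig reaction, giving 23.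

**Further compounds**

F1 | step 9 | 2-{[(3E,6S,7S)-8-[(tert-butyldimethylsilyl)oxy]-2,6-dimethyl-7-(2-methyloxiran-2-yl)oct-3-en-2-yl]oxy}-6-fluoropyridine (both epimers at the oxirane carbon) | CC(C)(Oc1cccc(F)n1)/C=C/C[C@H](C)[C@@H](CO[Si](C)(C)C(C)(C)C)C1(C)CO1
F2 | step 9 | [(1R,2R,3S,5S)-2-{[(tert-butyldimethylsilyl)oxy]methyl}-1,3-dimethyl-5-(2-methylprop-1-en-1-yl)cyclopentyl]methanol | CC(C)=C[C@@H]1C[C@H](C)[C@@H](CO[Si](C)(C)C(C)(C)C)[C@]1(C)CO
F3 | step 9 | (1R,2R,3S,5S)-2-{[(tert-butyldimethylsilyl)oxy]methyl}-1,3-dimethyl-5-(2-methylprop-1-en-1-yl)cyclopentane-1-carbaldehyde | CC(C)=C[C@@H]1C[C@H](C)[C@@H](CO[Si](C)(C)C(C)(C)C)[C@]1(C)C=O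
F4 | step 9 | tert-butyl (E)-3-[(1R,2R,3S,5S)-2-{[(tert-butyldimethylsilyl)oxy]methyl}-1,3-dimethyl-5-(2-methylprop-1-en-1-yl)cyclopentyl]prop-2-enoate | CC(C)=C[C@@H]1C[C@H](C)[C@@H](CO[Si](C)(C)C(C)(C)C)[C@]1(C)/C=C/C(=O)OC(C)(C)C
F5 | step 2 | tert-butyldimethyl[(3-methylbut-2-en-1-yl)oxy]silane | CC(C)=CCO[Si](C)(C)C(C)(C)C
F6 | step 2 | (E)-4-[(tert-butyldimethylsilyl)oxy]-2-methylbut-2-en-1-ol | OC/C(C)=C/CO[Si](C)(C)C(C)(C)C
F7 | step 2 | (E)-4-[(tert-butyldimethylsilyl)oxy]-2-methylbut-2-en-1-yl propanoate | CCC(=O)OC/C(C)=C/CO[Si](C)(C)C(C)(C)C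
F8 | step 11 | tert-butyl 3-[(1R,2R,3S,5S)-2-[(4-formyl-3-hydroxyphenoxy)methyl]-1,3-dimethyl-5-(2-methylprop-1-en-1-yl)cyclopentyl]propanoate | CC(C)=C[C@@H]1C[C@H](C)[C@@H](COc2ccc(C=O)c(O)c2)[C@]1(C)CCC(=O)OC(C)(C)C
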